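**Retrosynthetic overview**
- Target ⇒ unprotected bis(o‑prenylphenol) benzophenone: the pyran O–C bond is made last, by dehydrogenation to an o‑quinone methide and oxa‑6π electrocyclisation (the prenyl → chromene path proposed in the biosynthesis), and it must occur on the resorcinol ring only.
- Bis(o‑prenylphenol) ⇒ dibromo‑trihydroxybenzophenone: both aryl–prenyl bonds are made in one double Stille prenylation.
- Dibromo ketone ⇒ 4‑bromoresorcinol + 2‑bromo‑3‑hydroxybenzoic acid (aryl–C(=O) bond, Friedel–Crafts); the two bromines fix both prenyl positions.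
- Ring order: both benzene rings are bought; the 2H‑pyran is the only ring formed and is closed in the last step. No protecting groups.

Assumption: the target has no stereocentre and no stereogenic double bond, so it is achiral and the SMILES as given is its only stereoisomer.
Assumption: 2‑bromo‑3‑hydroxybenzoic acid and tributyl(prenyl)stannane are bought as catalogue reagents.

**Step 1**
Reactants: 1 4‑bromoresorcinol (4‑bromobenzene‑1,3‑diol); 2 2‑bromo‑3‑hydroxybenzoic acid
Product: 3 (2‑bromo‑3‑hydroxyphenyl)(5‑bromo‑2,4‑dihydroxyphenyl)methanone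
Conditions: Eaton's reagent (P2O5–MeSO3H, 1:10 w/w), 70 °C, 3 h; then ice–water
Reagents that add atoms: none
Why: Friedel–Crafts acylation with the free carboxylic acid activated in P2O5–MeSO3H: 4‑bromoresorcinol reacts at C6, the only position para to one hydroxyl and ortho to the other that is not flanked by both, so the bromine lands at C5 of the new 2,4‑dihydroxybenzoyl ring, while the acid partner is too deactivated (CO2H, Br) to acylate itself; no stereocentre is formed.

**Step 2**
Reactants: 3 (2‑bromo‑3‑hydroxyphenyl)(5‑bromo‑2,4‑dihydroxyphenyl)methanone; 4 tributyl(3‑methylbut‑2‑en‑1‑yl)stannane (3.0 equiv)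
Product: 6 [2,4‑dihydroxy‑5‑(3‑methylbut‑2‑en‑1‑yl)phenyl][3‑hydroxy‑2‑(3‑methylbut‑2‑en‑1‑yl)phenyl]methanone, via ring‑A monoprenyl monobromide 5 (not isolated)
Conditions: Pd(PPh3)4 (10 mol %), degassed DMF, 100 °C, 16 h
Reagents that add atoms: none
Why: Two‑fold Stille cross‑coupling under neutral conditions that tolerate the three free phenols: the ketone‑activated ring‑A C–Br is expected to undergo oxidative addition first (giving 5) and the electron‑rich ring‑B C–Br second, each aryl–Pd–prenyl intermediate reductively eliminates at the unsubstituted allyl terminus to give the linear prenyl group, and the absence of base keeps the 2‑hydroxy‑2'‑bromobenzophenone from closing to a xanthone.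

**Step 3**
Reactants: 6 [2,4‑dihydroxy‑5‑(3‑methylbut‑2‑en‑1‑yl)phenyl][3‑hydroxy‑2‑(3‑methylbut‑2‑en‑1‑yl)phenyl]methanone
Product: 8 cudraphenone A, (7‑hydroxy‑2,2‑dimethyl‑2H‑chromen‑6‑yl)[3‑hydroxy‑2‑(3‑methylbut‑2‑en‑1‑yl)phenyl]methanone, via ortho‑quinone methide 7 (not isolated)
Conditions: DDQ (1.05 equiv, portionwise), PhH, 25 → 50 °C, 2 h
Reagents that add atoms: none
Why: DDQ dehydrogenation of an o‑prenylphenol followed by oxa‑6π electrocyclisation, the laboratory counterpart of the biosynthetic prenyl‑to‑chromene oxidation: hydride should be abstracted only from the ring‑B benzylic CH2, which is ortho to the 4‑OH, para to the 2‑OH and meta to the ketone, whereas the ring‑A prenyl has one OH donor and an ortho carbonyl and should react far more slowly, and the resulting (Z)‑o‑quinone methide 7 can close only onto the 4‑oxygen, giving the linear 6‑acyl‑7‑hydroxy‑2,2‑dimethyl‑2H‑chromene with no stereocentre created.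

**Compound list**
1 | 4‑bromoresorcinol (4‑bromobenzene‑1,3‑diol) | Oc1ccc(Br)c(O)c1 | starting material
2 | 2‑bromo‑3‑hydroxybenzoic acid | O=C(O)c1cccc(O)c1Br | starting material
3 | (2‑bromo‑3‑hydroxyphenyl)(5‑bromo‑2,4‑dihydroxyphenyl)methanone | O=C(c1cccc(O)c1Br)c1cc(Br)c(O)cc1O | intermediate
4 | tributyl(3‑methylbut‑2‑en‑1‑yl)stannane | CCCC[Sn](CCCC)(CCCC)CC=C(C)C | starting material
5 | (5‑bromo‑2,4‑dihydroxyphenyl)[3‑hydroxy‑2‑(3‑methylbut‑2‑en‑1‑yl)phenyl]methanone | CC(C)=CCc1c(O)cccc1C(=O)c1cc(Br)c(O)cc1O | intermediate (not isolated)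
6 | [2,4‑dihydroxy‑5‑(3‑methylbut‑2‑en‑1‑yl)phenyl][3‑hydroxy‑2‑(3‑methylbut‑2‑en‑1‑yl)phenyl]methanone | CC(C)=CCc1c(O)cccc1C(=O)c1cc(CC=C(C)C)c(O)cc1O | intermediate
7 | (6Z)‑3‑hydroxy‑4‑[3‑hydroxy‑2‑(3‑methylbut‑2‑en‑1‑yl)benzoyl]‑6‑(3‑methylbut‑2‑en‑1‑ylidene)cyclohexa‑2,4‑dien‑1‑one | CC(C)=C/C=C1/C=C(C(=O)c2cccc(O)c2CC=C(C)C)C(O)=CC1=O | intermediate (not isolated)
8 | cudraphenone A, (7‑hydroxy‑2,2‑dimethyl‑2H‑chromen‑6‑yl)[3‑hydroxy‑2‑(3‑methylbut‑2‑en‑1‑yl)phenyl]methanone | CC(C)=CCc1c(O)cccc1C(=O)c1cc2c(cc1O)OC(C)(C)C=C2 | target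

**Total step count:** 3
**Longest linear sequence:** 3

**Steps most likely to fail, with fallbacks**

Step 2 (highest risk). The prenyl group may be delivered at its substituted terminus (reverse prenyl), and coupling may be slow at the di‑ortho‑substituted ring‑A carbon or the electron‑rich ring‑B carbon. The fallback sets out from 3 and replaces direct prenyl transfer by allylation followed by olefin metathesis. A two‑fold Stille coupling with allyltributylstannane (Pd(PPh3)4, DMF, 100 °C), which has no regiochemical ambiguity and a smaller nucleophile, gives (2‑allyl‑3‑hydroxyphenyl)(5‑allyl‑2,4‑dihydroxyphenyl)methanone F2. Two‑fold cross‑metathesis of F2 with excess 2‑methylbut‑2‑ene (Grubbs II, CH2Cl2, 40 °C) turns both allyl groups into prenyl groups and comes back to the route at 6.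

Step 3. DDQ may also dehydrogenate the ring‑A prenylphenol (bis‑chromene) or over‑oxidise the product. The fallback sets out from 5, which is isolated by running step 2 with 1.0 equiv of 4 at 80 °C, and generates the same o‑quinone methide without an oxidant. A Heck reaction of the remaining ring‑B bromide with 2‑methylbut‑3‑en‑2‑ol (Pd(OAc)2, P(o‑tol)3, NaHCO3, DMF, 110 °C) gives (E)‑[2,4‑dihydroxy‑5‑(3‑hydroxy‑3‑methylbut‑1‑en‑1‑yl)phenyl][3‑hydroxy‑2‑(3‑methylbut‑2‑en‑1‑yl)phenyl]methanone F3. Catalytic PPTS (CH2Cl2, 40 °C) ionises the tertiary allylic alcohol of F3 and, after loss of water, comes back to the route at 7, which electrocyclises to 8; the ring‑A prenyl group cannot react because no oxidant is present.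

Step 1. Hot strong acid may cause bromine migration or loss from 1, or sluggish acylation by the ortho‑bromo acid. The fallback sets out from 2 and introduces the ring‑B bromine after the ketone is made. Acylation of plain resorcinol with 2 (Eaton's reagent, 70 °C), which is more nucleophilic and has no halogen to scramble, gives (2‑bromo‑3‑hydroxyphenyl)(2,4‑dihydroxyphenyl)methanone F1. Monobromination of F1 (NBS 1.0 equiv, MeCN, 0 °C) should go to C5 of the chelated resorcinol ring (para to 2‑OH, ortho to 4‑OH; ring A is deactivated) and comes back to the route at 3.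

**Further compounds**
F1 | step 1 | (2‑bromo‑3‑hydroxyphenyl)(2,4‑dihydroxyphenyl)methanone | O=C(c1cccc(O)c1Br)c1ccc(O)cc1O
F2 | step 2 | (2‑allyl‑3‑hydroxyphenyl)(5‑allyl‑2,4‑dihydroxyphenyl)methanone | C=CCc1c(O)cccc1C(=O)c1cc(CC=C)c(O)cc1O
F3 | step 3 | (E)‑[2,4‑dihydroxy‑5‑(3‑hydroxy‑3‑methylbut‑1‑en‑1‑yl)phenyl][3‑hydroxy‑2‑(3‑methylbut‑2‑en‑1‑yl)phenyl]methanone | CC(C)=CCc1c(O)cccc1C(=O)c1cc(/C=C/C(C)(C)O)c(O)cc1O
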